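(The runs come from a simulation with made-up constants; scatter was added.)

At 2.50 min, my last reading of the beta flask, I have a decision to make: do I leave the charge as it stands, and which product do I plan for at 5.0 min?

| flask | starting material | first nucleophile | second nucleophile | protic impurity | remark | time |
|---|---|---|---|---|---|---|
| beta | 5.0 × 10⁻⁴ M (in portions, 3) | 2 equiv | 0.90 equiv | 0.15 mM | the very flask that is asked about, followed so far; portions every 1.5 min |  |
| alpha | 7.5 × 10⁻⁴ M (in portions, 3) | 2 equiv | 0.90 equiv | 0.15 mM | run made earlier; portions every 1.5 min |  |
| flask | 5.0 × 10⁻⁴ M (in portions, 3) | 2.00 equiv | 0.900 equiv | 0.150 mM | the portions of starting material follow each other after 1.5 min, the first at the start | 5.0 min |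

beta run (percent of the starting material charged)

| time / min | other capture product / % | solvolysis product / % | starting material / % | intermediate / % | target / % |
|---|---|---|---|---|---|
| 0.167 | 1.7 | 2.0 | 29.0 | 0.5 | 0 |
| 0.417 | 4.5 | 3.1 | 23.0 | 0 | 0 |
| 0.667 | 6.3 | 4.8 | 18.2 | 0.3 | 0 |
| 1.00 | 8.4 | 6.3 | 13.3 | 0 | 0.1 |
| 1.50 | 9.9 | 8.3 | 8.6 | 0 | 0.1 |
| 2.00 | 15.0 | 14.5 | 27.2 | 0.1 | 0 |
| 2.50 | 19.1 | 18.0 | 17.7 | 0 | 0 |

alpha run (percent of the starting material charged)

| time / s | other capture product / % | solvolysis product / % | starting material / % | intermediate / % | target / % |
|---|---|---|---|---|---|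
| 10.0 | 2.2 | 0.9 | 28.4 | 0 | 0.4 |
| 15.0 | 3.5 | 2.0 | 26.4 | 0 | 0.5 |
| 20.0 | 3.8 | 1.7 | 24.1 | 0 | 0.4 |
| 30.0 | 5.9 | 3.0 | 20.9 | 0.3 | 0.8 |
| 50.0 | 8.5 | 4.6 | 15.3 | 0 | 0.1 |
| 80.0 | 11.2 | 6.0 | 10.2 | 0.4 | 0.4 |
| 120 | 18.3 | 11.5 | 27.0 | 0 | 0 |

(readings scatter by 0.3 percentage points)

1. where most of what was charged as starting material, at 5.0 min is found (solvolysis product / target / starting material / other capture product / intermediate)
2. the largest share itself, whichever of these holds it, in percent of the starting material charged

- a reading or a percentage of starting material is of its free form alone
- a reading at the moment of an addition is taken just before it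
- percentages count the whole charge, also what has not yet gone in

1. I treat the intermediate as a short-lived node with two exits: solvolysis at a first-order rate, and capture at a rate proportional to [second nucleophile]. The ratio of other capture product made to solvolysis product made, divided by [second nucleophile], should then stay constant.

2. Dividing by the charged [second nucleophile], the beta flask at 1.50 min reads 2650 L mol⁻¹ and the alpha flask at 80.0 s reads 2770 L mol⁻¹. Two different charges give about the same figure. I keep the mean, 2710 L mol⁻¹, as the capture number: product ratio per unit [second nucleophile], a selectivity factor.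

3. I work with the fraction of second nucleophile left. By the capture number, the beta flask makes the two products at equal rates when that fraction stands near 82.1 %, an estimate I call the tie value.

4. From 1.50 min to 2.50 min the beta flask gains 9.2 percentage points of other capture product against 9.7 points of solvolysis product. That reads as a fraction left of 77.8 %, a loose reading at a scatter of 0.3 points. The last interval of the alpha flask reads 70.6 %.

5. No second nucleophile is added, so I expect the fraction to keep falling. In the last beta reading other capture product leads by just 1.1 points, with a portion still to come. My reckoning therefore puts solvolysis product ahead at 5.0 min, though it gives no share, and I leave the charge alone.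

6. The forecast also says solvolysis product, at 37.5 %: “It is close, but solvolysis leads.”

The flask gives solvolysis product at 39.6 %, with second nucleophile at 36.6 % of its charge. Its final product ratio, set against the capture number, reads as a mean fraction left of 66.8 %, below the tie value. A neighbour charged with 0.0013 M has a tie value of 31.6 %, so carrying that mean fraction over gives a ratio of 2.11. The neighbour's simulated ratio is 2.06, with other capture product on top at 48.4 % against 23.5 % solvolysis product.

    first nucleophile + intermediate ⇌ target (K = 1790 L mol⁻¹, k = 2470 L mol⁻¹ s⁻¹)
    second nucleophile + protic impurity → quenched reagent (k = 21.6 L mol⁻¹ s⁻¹)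
    starting material ⇌ dormant form (K = 1.70, k = 0.00432 s⁻¹)
    second nucleophile + intermediate → other capture product (k = 7120 L mol⁻¹ s⁻¹)
    intermediate → solvolysis product (k = 2.32 s⁻¹)
    starting material → intermediate (k = 0.0114 s⁻¹)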